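**Retrosynthetic overview**

- The target is reached from a bis-silylated quinone by desilylation and re-oxidation of a temporary C4 alcohol; ring B is the last ring formed.
- The strategy rests on ring B being a 2',5'-dioxo-4'-methoxy quinone whose only carbon substituent is chromanone C2 at C1'. C1'/C6' are therefore taken from an alkyne and C2'–C5' from a 4-hydroxy-3-methoxycyclobutenone, and thermal ring expansion forms the C1'–C2' bond.
- The cyclobutenone precursor comes from the lithium acetylide of a (2S)-2-ethynylchroman and 3-methoxycyclobutene-1,2-dione, itself made from dimethyl squarate.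
- The C2 stereocentre comes from a CuI-catalysed enantioselective alkynylation of 5-hydroxy-7-methoxy-6,8-dimethylchromone with trimethylsilylacetylene; the C4 ketone is then masked by reduction and silylation.
- The chromone comes from phloroacetophenone by C-methylation, O-methylation and enaminone cyclisation. Ring order: A (bought), then C, then B.

Key step: step 9

**Assumptions**

- The sense of induction of the CuI/StackPhos alkynylation on this chromone is assumed to follow that of simple chromones; the ligand antipode that delivers the (2S) product is used, and the absolute configuration of 9 should be verified (chiral HPLC against the racemate from the ligand-free reaction, and a CD comparison with simple (2S)-2-alkynylchromanones) before material is carried forward.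
- The borohydride reduction is expected to give mainly the 2,4-cis alcohol, which is the isomer drawn. C4 and the cyclobutenone carbinol carbon are temporary centres, so any minor isomer converges later.

**Route**

Step 1
Reactants: 1 2',4',6'-trihydroxyacetophenone (phloroacetophenone)
Product: 2 2',4',6'-trihydroxy-3',5'-dimethylacetophenone
Conditions: MeI (2.2 equiv), NaOMe (3 equiv), MeOH, 0 °C → reflux
Reagents that add atoms: iodomethane, CI
Why: Base-mediated nuclear C-methylation of a phloroglucinol (the phenoxide of 1 reacts as a carbon nucleophile at both free ring positions in methanol), a known if unselective route to this acetophenone, from which mono- and over-methylated material is removed by crystallisation.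

Step 2
Reactants: 2 2',4',6'-trihydroxy-3',5'-dimethylacetophenone
Product: 3 2',6'-dihydroxy-4'-methoxy-3',5'-dimethylacetophenone
Conditions: Me2SO4 (1.0 equiv), K2CO3 (1.1 equiv), acetone, rt
Reagents that add atoms: dimethyl sulfate, COS(=O)(=O)OC
Why: Williamson O-methylation with one equivalent of reagent: the 4'-hydroxyl para to the acetyl group is the most acidic and is not tied up in a hydrogen bond to the carbonyl, so it should be methylated ahead of the two chelated ortho hydroxyls.

Step 3
Reactants: 3 2',6'-dihydroxy-4'-methoxy-3',5'-dimethylacetophenone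
Product: 5 5-hydroxy-7-methoxy-6,8-dimethyl-4H-chromen-4-one, via enaminone 4 (not isolated)
Conditions: Me2NCH(OMe)2, PhMe, 90 °C; then conc. HCl, CH2Cl2, 40 °C
Reagents that add atoms: N,N-dimethylformamide dimethyl acetal, CN(C)C(OC)OC
Why: Enaminone route to 2,3-unsubstituted chromones: condensation of the acetyl CH3 with the amide acetal gives 4, and acid then promotes conjugate addition of an ortho hydroxyl (the two are equivalent) and loss of dimethylamine to close ring C.

Step 4
Reactants: 5 5-hydroxy-7-methoxy-6,8-dimethyl-4H-chromen-4-one; 6 trimethylsilylacetylene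
Product: 9 (2S)-5-hydroxy-7-methoxy-6,8-dimethyl-2-[(trimethylsilyl)ethynyl]chroman-4-one, via bis(silyloxy)benzopyrylium triflate 7 (not isolated), via bis-silyl alkynyl-2H-chromene 8 (not isolated)
Conditions: TMSOTf (2.5 equiv), iPr2NEt (3 equiv), CuI (10 mol %), (S)-StackPhos (12 mol %), PhMe, −78 → −40 °C; then 1 M HCl, THF, 0 °C
Reagents that add atoms: none
Why: Copper-catalysed enantioselective alkynylation of chromones: the silyl triflate silylates the C5 phenol and the carbonyl oxygen to give the benzopyrylium ion 7, the copper acetylide formed from 6 adds at C2, and the chiral P,N-ligand on copper differentiates the two faces of the planar cation and so sets C2 as S; acidic work-up hydrolyses the silyl enol ether and the aryl silyl ether of 8.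

Step 5
Reactants: 9 (2S)-5-hydroxy-7-methoxy-6,8-dimethyl-2-[(trimethylsilyl)ethynyl]chroman-4-one
Product: 11 (2S,4S)-2-ethynyl-7-methoxy-6,8-dimethylchromane-4,5-diol, via silylalkynyl cis-diol 10 (not isolated)
Conditions: NaBH4, THF/MeOH, 0 °C; then K2CO3 (0.5 equiv), rt; pH 7 buffer work-up
Reagents that add atoms: none
Why: Borohydride reduction of the chromanone carbonyl (hydride from the axial direction of the half-chair, giving the pseudo-equatorial alcohol cis to the C2 substituent; C4 is a temporary centre that is erased in step 11) followed by base-catalysed methanolysis of the alkynyl C–Si bond; reducing first removes the β-aryloxy ketone through which base could racemise C2 by ring opening.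

Step 6
Reactants: 11 (2S,4S)-2-ethynyl-7-methoxy-6,8-dimethylchromane-4,5-diol
Product: 12 (2S,4S)-4,5-bis(tert-butyldimethylsilyloxy)-2-ethynyl-7-methoxy-6,8-dimethylchromane
Conditions: TBSOTf (2.5 equiv), 2,6-lutidine (4 equiv), CH2Cl2, −78 → 0 °C
Reagents that add atoms: tert-butyldimethylsilyl trifluoromethanesulfonate, CC(C)(C)[Si](C)(C)OS(=O)(=O)C(F)(F)F
Why: Standard silylation with a silyl triflate and a hindered pyridine base, forceful enough for the peri-crowded benzylic alcohol while the excess base protects the acid-labile electron-rich benzylic C–O bond and the terminal alkyne C–H is left alone.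

Step 7
Reactants: 13 dimethyl squarate
Product: 15 3-methoxycyclobut-3-ene-1,2-dione, via 4-hydroxy-2,3-dimethoxycyclobutenone 14 (not isolated)
Conditions: LiAlH(OtBu)3 (1.05 equiv), THF, −78 °C, 1 M HCl quench; then 12 M HCl (cat.), CH2Cl2, rt
Reagents that add atoms: water, O
Why: Known route from squarate diesters to semisquarate esters: the bulky hydride adds once to a carbonyl group, and acid then ionises the allylic carbinol of 14, water captures the methoxy-stabilised cation at the former C2 and methanol is lost, which transposes the carbonyl and leaves C–H next to C–OMe.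

Step 8
Reactants: 12 (2S,4S)-4,5-bis(tert-butyldimethylsilyloxy)-2-ethynyl-7-methoxy-6,8-dimethylchromane; 15 3-methoxycyclobut-3-ene-1,2-dione
Product: 17 4-{[(2S,4S)-4,5-bis(tert-butyldimethylsilyloxy)-7-methoxy-6,8-dimethylchroman-2-yl]ethynyl}-4-hydroxy-3-methoxycyclobut-2-en-1-one (both epimers at the cyclobutenone carbinol carbon), via lithium acetylide 16 (not isolated)
Conditions: n-BuLi (1.05 equiv), THF, −78 °C; cannulate into 15 (1.3 equiv), THF, −78 °C; sat. NH4Cl
Reagents that add atoms: none
Why: 1,2-Addition of a lithium acetylide to a cyclobutenedione: of the two carbonyls of 15 the one flanked by C–OMe is a simple enone carbonyl while the other is a vinylogous ester, so the hard nucleophile should attack the former and place the carbinol carbon between C=O and C–OMe as the rearrangement requires; the carbinol epimers are both carried on.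

Step 9
Reactants: 17 4-{[(2S,4S)-4,5-bis(tert-butyldimethylsilyloxy)-7-methoxy-6,8-dimethylchroman-2-yl]ethynyl}-4-hydroxy-3-methoxycyclobut-2-en-1-one
Product: 20 2-[(2S,4S)-4,5-bis(tert-butyldimethylsilyloxy)-7-methoxy-6,8-dimethylchroman-2-yl]-5-methoxy-1,4-benzoquinone, via alkynyl vinylketene 18 (not isolated), via aryl diradical 19 (not isolated)
Conditions: PhMe (0.01 M, degassed), 110 °C
Reagents that add atoms: none
Why: Heating effects conrotatory 4π-electrocyclic opening of the cyclobutenone C1–C4 bond with the hydroxyl rotating outward and the alkynyl group inward, so ketene 18 forms with its ketene carbon next to the alkyne. The ketene carbon then bonds to the distal alkyne carbon (the one carrying chroman C2), which forms the C1'–C2' bond and closes ring B in a six-membered mode to the phenoxyl/aryl σ-diradical 19; transfer of the hydroxyl hydrogen to the ring carbon radical gives the quinone directly at its final oxidation level. This is the Moore rearrangement of 4-alkynyl-4-hydroxycyclobutenones to 1,4-benzoquinones. No stereocentre is created, the neutral thermal conditions leave C2 (S) and the silyl ethers untouched, and both carbinol epimers of 17 converge on 20. The selectivity needed is six- over five-membered closure (ketene carbon to the proximal alkyne carbon, which would give an alkylidenecyclopentenedione), and it is secured by the sp3 C2 substituent on the alkyne terminus, which offers no stabilisation to the exocyclic vinyl radical of the five-membered path. High dilution and degassing suppress bimolecular reactions of the ketene and the diradical.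

Step 10
Reactants: 20 2-[(2S,4S)-4,5-bis(tert-butyldimethylsilyloxy)-7-methoxy-6,8-dimethylchroman-2-yl]-5-methoxy-1,4-benzoquinone
Product: 21 2-[(2S,4S)-4,5-dihydroxy-7-methoxy-6,8-dimethylchroman-2-yl]-5-methoxy-1,4-benzoquinone
Conditions: Bu4NF (4 equiv), AcOH (4 equiv), THF, 0 °C → rt
Reagents that add atoms: none
Why: Fluoride-mediated cleavage of the aryl and the secondary benzylic silyl ethers, buffered with acetic acid so that the medium is neither basic enough to attack the methoxyquinone or open ring C nor acidic enough to ionise the electron-rich benzylic alcohol.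

Step 11
Reactants: 21 2-[(2S,4S)-4,5-dihydroxy-7-methoxy-6,8-dimethylchroman-2-yl]-5-methoxy-1,4-benzoquinone
Product: 22 2-[(2S)-5-hydroxy-7-methoxy-6,8-dimethyl-4-oxochroman-2-yl]-5-methoxy-1,4-benzoquinone (CNP0208927.1)
Conditions: MnO2 (activated, 20 equiv), CH2Cl2, rt
Reagents that add atoms: none
Why: MnO2 oxidation of a benzylic alcohol on an electron-rich ring under neutral heterogeneous conditions returns the C4 ketone, which is at once stabilised by the hydrogen bond from the C5 hydroxyl, and removes the temporary C4 stereocentre without touching C2.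

**Compound list**

1 | 2',4',6'-trihydroxyacetophenone | CC(=O)c1c(O)cc(O)cc1O | starting material
2 | 2',4',6'-trihydroxy-3',5'-dimethylacetophenone | CC(=O)c1c(O)c(C)c(O)c(C)c1O | intermediate
3 | 2',6'-dihydroxy-4'-methoxy-3',5'-dimethylacetophenone | CC(=O)c1c(O)c(C)c(OC)c(C)c1O | intermediate
4 | (E)-1-(2,6-dihydroxy-4-methoxy-3,5-dimethylphenyl)-3-(dimethylamino)prop-2-en-1-one | CN(C)/C=C/C(=O)c1c(O)c(C)c(OC)c(C)c1O | intermediate
5 | 5-hydroxy-7-methoxy-6,8-dimethyl-4H-chromen-4-one | O=c1ccoc2c(C)c(OC)c(C)c(O)c12 | intermediate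
6 | trimethylsilylacetylene | C[Si](C)(C)C#C | starting material
7 | 7-methoxy-6,8-dimethyl-4,5-bis(trimethylsilyloxy)chromenylium trifluoromethanesulfonate | C[Si](C)(C)Oc1cc[o+]c2c(C)c(OC)c(C)c(O[Si](C)(C)C)c12.[O-]S(=O)(=O)C(F)(F)F | intermediate
8 | (2S)-7-methoxy-6,8-dimethyl-4,5-bis(trimethylsilyloxy)-2-[(trimethylsilyl)ethynyl]-2H-chromene | C[Si](C)(C)C#C[C@@H]1C=C(O[Si](C)(C)C)c2c(O[Si](C)(C)C)c(C)c(OC)c(C)c2O1 | intermediate
9 | (2S)-5-hydroxy-7-methoxy-6,8-dimethyl-2-[(trimethylsilyl)ethynyl]chroman-4-one | C[Si](C)(C)C#C[C@@H]1CC(=O)c2c(O)c(C)c(OC)c(C)c2O1 | intermediate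
10 | (2S,4S)-7-methoxy-6,8-dimethyl-2-[(trimethylsilyl)ethynyl]chromane-4,5-diol | C[Si](C)(C)C#C[C@@H]1C[C@H](O)c2c(O)c(C)c(OC)c(C)c2O1 | intermediate
11 | (2S,4S)-2-ethynyl-7-methoxy-6,8-dimethylchromane-4,5-diol | C#C[C@@H]1C[C@H](O)c2c(O)c(C)c(OC)c(C)c2O1 | intermediate
12 | (2S,4S)-4,5-bis(tert-butyldimethylsilyloxy)-2-ethynyl-7-methoxy-6,8-dimethylchromane | C#C[C@@H]1C[C@H](O[Si](C)(C)C(C)(C)C)c2c(O[Si](C)(C)C(C)(C)C)c(C)c(OC)c(C)c2O1 | intermediate
13 | dimethyl squarate | COC1=C(OC)C(=O)C1=O | starting material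
14 | 4-hydroxy-2,3-dimethoxycyclobut-2-en-1-one (racemic) | COC1=C(OC)C(=O)C1O | intermediate
15 | 3-methoxycyclobut-3-ene-1,2-dione | COC1=CC(=O)C1=O | intermediate
16 | {[(2S,4S)-4,5-bis(tert-butyldimethylsilyloxy)-7-methoxy-6,8-dimethylchroman-2-yl]ethynyl}lithium | [Li]C#C[C@@H]1C[C@H](O[Si](C)(C)C(C)(C)C)c2c(O[Si](C)(C)C(C)(C)C)c(C)c(OC)c(C)c2O1 | intermediate
17 | 4-{[(2S,4S)-4,5-bis(tert-butyldimethylsilyloxy)-7-methoxy-6,8-dimethylchroman-2-yl]ethynyl}-4-hydroxy-3-methoxycyclobut-2-en-1-one (carbinol epimers) | COC1=CC(=O)C1(O)C#C[C@@H]2C[C@H](O[Si](C)(C)C(C)(C)C)c3c(O[Si](C)(C)C(C)(C)C)c(C)c(OC)c(C)c3O2 | intermediate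
18 | (3Z)-6-[(2S,4S)-4,5-bis(tert-butyldimethylsilyloxy)-7-methoxy-6,8-dimethylchroman-2-yl]-4-hydroxy-3-methoxyhexa-1,3-dien-5-yn-1-one | O=C=C/C(OC)=C(/O)C#C[C@@H]1C[C@H](O[Si](C)(C)C(C)(C)C)c2c(O[Si](C)(C)C(C)(C)C)c(C)c(OC)c(C)c2O1 | intermediate
19 | 2-[(2S,4S)-4,5-bis(tert-butyldimethylsilyloxy)-7-methoxy-6,8-dimethylchroman-2-yl]-4-hydroxy-5-methoxyphenoxyl-3-yl diradical | COc1cc([O])c([c]c1O)[C@@H]2C[C@H](O[Si](C)(C)C(C)(C)C)c3c(O[Si](C)(C)C(C)(C)C)c(C)c(OC)c(C)c3O2 | intermediate
20 | 2-[(2S,4S)-4,5-bis(tert-butyldimethylsilyloxy)-7-methoxy-6,8-dimethylchroman-2-yl]-5-methoxy-1,4-benzoquinone | COC1=CC(=O)C([C@@H]2C[C@H](O[Si](C)(C)C(C)(C)C)c3c(O[Si](C)(C)C(C)(C)C)c(C)c(OC)c(C)c3O2)=CC1=O | intermediate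
21 | 2-[(2S,4S)-4,5-dihydroxy-7-methoxy-6,8-dimethylchroman-2-yl]-5-methoxy-1,4-benzoquinone | COC1=CC(=O)C([C@@H]2C[C@H](O)c3c(O)c(C)c(OC)c(C)c3O2)=CC1=O | intermediate
22 | 2-[(2S)-5-hydroxy-7-methoxy-6,8-dimethyl-4-oxochroman-2-yl]-5-methoxy-1,4-benzoquinone | COC1=CC(=O)C([C@@H]2CC(=O)c3c(O)c(C)c(OC)c(C)c3O2)=CC1=O | target

**Step count**

Total steps: 11. Longest linear sequence: 10 steps (steps 1–6 and 8–11); step 7 is a one-step side branch from dimethyl squarate.

**Steps most likely to fail, with fallbacks**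

1. Step 9. The ketene may close onto the proximal alkyne carbon in a five-membered mode, the hydroxyl may rotate inward so that the ketene is trapped as a furanone, or the benzylic silyl ether may be lost on heating. The fallback sets out from 12 and returns at 20. Pd-catalysed hydrostannylation (Bu3SnH, PdCl2(PPh3)2 cat., THF, 0 °C) should give tributyl{(E)-2-[(2S,4S)-4,5-bis(tert-butyldimethylsilyloxy)-7-methoxy-6,8-dimethylchroman-2-yl]vinyl}stannane F1. Tin–lithium exchange (n-BuLi, THF, −78 °C) gives the (E)-alkenyllithium F2, which adds to 15 at the same carbonyl as in step 8 to give the 4-alkenyl-4-hydroxy-3-methoxycyclobutenone F3. Thermolysis (PhMe, 110 °C) opens F3 to the dienylketene F4, whose 6π-electrocyclisation can only form a six-membered ring, the cyclohexadienone F5, and this enolises to the hydroquinone F6. Ag2O (Et2O, MgSO4, rt) oxidises F6 to 20; this oxidation is far easier than any oxidation of ring A, so the advantage of the strategy is kept.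

2. Step 4. Conversion or facial discrimination may be poor in the addition to a crowded, strongly donor-substituted 4,5-bis(silyloxy)benzopyrylium ion. The fallback sets out from 5 (with 6) and returns at 11. Without a chiral ligand (CuI cat., iPr2NEt, TMSOTf, CH2Cl2, −40 °C, through 7) the alkynylation gives the racemic bis-silyl 2-alkynyl-2H-chromene F7 and, after acidic work-up, the racemic 2-[(trimethylsilyl)ethynyl]chromanone F8. Reduction and desilylation as in step 5 pass through the racemic silylalkynyl cis-diol F9 to the racemic cis-2-ethynylchromane-4,5-diol F10. Lipase kinetic resolution (immobilised Candida antarctica lipase B, vinyl acetate, MTBE, 30 °C) should acetylate the (4R)-alcohol, as expected from the Kazlauskas rule, to the (2R,4R)-acetate F11 and leave (2S,4S)-11, which is separated and carried on.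

3. Step 10. The methoxyquinone may degrade under fluoride, the crowded C4 silyl ether may cleave incompletely, or the unmasked electron-rich o-hydroxybenzylic alcohol may ionise. The fallback sets out from 20 and returns at 22. DDQ (CH2Cl2/pH 7 buffer, 0 °C → rt) abstracts hydride from the benzylic C4–H of the silyl ether and should give the ketone directly, 2-[(2S)-5-(tert-butyldimethylsilyloxy)-7-methoxy-6,8-dimethyl-4-oxochroman-2-yl]-5-methoxy-1,4-benzoquinone F12, so that no free benzylic alcohol is ever formed. The remaining aryl silyl ether, activated by the peri carbonyl, is then cleaved with Et3N·3HF (MeCN, rt) to give 22.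

**Further compounds**

F1 | step 9 | tributyl{(E)-2-[(2S,4S)-4,5-bis(tert-butyldimethylsilyloxy)-7-methoxy-6,8-dimethylchroman-2-yl]vinyl}stannane | CCCC[Sn](CCCC)(CCCC)/C=C/[C@@H]1C[C@H](O[Si](C)(C)C(C)(C)C)c2c(O[Si](C)(C)C(C)(C)C)c(C)c(OC)c(C)c2O1
F2 | step 9 | {(E)-2-[(2S,4S)-4,5-bis(tert-butyldimethylsilyloxy)-7-methoxy-6,8-dimethylchroman-2-yl]vinyl}lithium | [Li]/C=C/[C@@H]1C[C@H](O[Si](C)(C)C(C)(C)C)c2c(O[Si](C)(C)C(C)(C)C)c(C)c(OC)c(C)c2O1
F3 | step 9 | 4-{(E)-2-[(2S,4S)-4,5-bis(tert-butyldimethylsilyloxy)-7-methoxy-6,8-dimethylchroman-2-yl]vinyl}-4-hydroxy-3-methoxycyclobut-2-en-1-one (carbinol epimers) | COC1=CC(=O)C1(O)/C=C/[C@@H]2C[C@H](O[Si](C)(C)C(C)(C)C)c3c(O[Si](C)(C)C(C)(C)C)c(C)c(OC)c(C)c3O2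
F4 | step 9 | (3Z,5E)-6-[(2S,4S)-4,5-bis(tert-butyldimethylsilyloxy)-7-methoxy-6,8-dimethylchroman-2-yl]-4-hydroxy-3-methoxyhexa-1,3,5-trien-1-one | O=C=C/C(OC)=C(/O)\C=C\[C@@H]1C[C@H](O[Si](C)(C)C(C)(C)C)c2c(O[Si](C)(C)C(C)(C)C)c(C)c(OC)c(C)c2O1
F5 | step 9 | 6-[(2S,4S)-4,5-bis(tert-butyldimethylsilyloxy)-7-methoxy-6,8-dimethylchroman-2-yl]-4-hydroxy-3-methoxycyclohexa-2,4-dien-1-one (epimers at C6 of the dienone) | COC1=CC(=O)C([C@@H]2C[C@H](O[Si](C)(C)C(C)(C)C)c3c(O[Si](C)(C)C(C)(C)C)c(C)c(OC)c(C)c3O2)C=C1O
F6 | step 9 | 2-[(2S,4S)-4,5-bis(tert-butyldimethylsilyloxy)-7-methoxy-6,8-dimethylchroman-2-yl]-5-methoxybenzene-1,4-diol | COc1cc(O)c(cc1O)[C@@H]2C[C@H](O[Si](C)(C)C(C)(C)C)c3c(O[Si](C)(C)C(C)(C)C)c(C)c(OC)c(C)c3O2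
F7 | step 4 | racemic 7-methoxy-6,8-dimethyl-4,5-bis(trimethylsilyloxy)-2-[(trimethylsilyl)ethynyl]-2H-chromene | C[Si](C)(C)C#CC1C=C(O[Si](C)(C)C)c2c(O[Si](C)(C)C)c(C)c(OC)c(C)c2O1
F8 | step 4 | racemic 5-hydroxy-7-methoxy-6,8-dimethyl-2-[(trimethylsilyl)ethynyl]chroman-4-one | C[Si](C)(C)C#CC1CC(=O)c2c(O)c(C)c(OC)c(C)c2O1
F9 | step 4 | racemic cis-7-methoxy-6,8-dimethyl-2-[(trimethylsilyl)ethynyl]chromane-4,5-diol | C[Si](C)(C)C#C[C@@H]1C[C@H](O)c2c(O)c(C)c(OC)c(C)c2O1.C[Si](C)(C)C#C[C@H]1C[C@@H](O)c2c(O)c(C)c(OC)c(C)c2O1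
F10 | step 4 | racemic cis-2-ethynyl-7-methoxy-6,8-dimethylchromane-4,5-diol | C#C[C@@H]1C[C@H](O)c2c(O)c(C)c(OC)c(C)c2O1.C#C[C@H]1C[C@@H](O)c2c(O)c(C)c(OC)c(C)c2O1
F11 | step 4 | (2R,4R)-2-ethynyl-5-hydroxy-7-methoxy-6,8-dimethylchroman-4-yl acetate | C#C[C@H]1C[C@@H](OC(C)=O)c2c(O)c(C)c(OC)c(C)c2O1
F12 | step 10 | 2-[(2S)-5-(tert-butyldimethylsilyloxy)-7-methoxy-6,8-dimethyl-4-oxochroman-2-yl]-5-methoxy-1,4-benzoquinone | COC1=CC(=O)C([C@@H]2CC(=O)c3c(O[Si](C)(C)C(C)(C)C)c(C)c(OC)c(C)c3O2)=CC1=O
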